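**Retrosynthetic overview**

- Broussonol A is reached by de-acetylation of its tetraacetate, which comes from a [3,3] Claisen shift of a 7-O-prenyl ether onto C8 (5-OH masked as acetate). The ether comes from the tetrahydroxy flavonol by selective 7-O-prenylation; the flavonol comes from the tris-MOM flavone by C3 lithiation, borylation and oxidation.
- Ring C of the flavone is cut at three bonds, O1–C8a, C4–C4a and O1–C2. This gives 3,5-bis(MOM-oxy)benzyne (ring A) and a chromenylpropiolic acid (ring B with its fused dimethylpyran).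
- Feature used: on ring A the ring oxygen O1 (on C8a) and the carbonyl carbon C4 (on C4a) sit on neighbouring carbons, the two carbons of an aryne. The C5 oxygen next to C4a polarises that aryne, while C8 still carries only hydrogen.
- Aryne precursor: phloroglucinol, bis-MOM phenol, N-isopropyl carbamate, ortho-silylation, triflate. Acid: 3,4-dihydroxybenzaldehyde, 4-O-(1,1-dimethylpropargyl) ether, MOM ether, propargyl Claisen/electrocyclisation, Corey–Fuchs, CO2.
- Ring order: rings A and B come from the aromatic starting materials; the dimethylpyran ring is closed in step 7 and the pyranone ring C in step 10.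

Key step: step 10

Remark on the chemistry: the target has no stereocentre. The C8 substituent is 2-methylbut-3-en-2-yl (1,1-dimethylallyl), which a [3,3] shift of a 7-O-prenyl ether delivers with the required allyl inversion.

**Route**

Step 1
Reactants: 1 phloroglucinol
Product: 2 3,5-bis(methoxymethoxy)phenol
Conditions: MOMCl (2 equiv), i-Pr2NEt, DMF, 0 °C to rt; chromatographic separation from mono- and tris-ethers
Reagents that add atoms: chloromethyl methyl ether COCCl
Why: O-alkylation of a phenol with an α-chloro ether (acetal-forming Williamson reaction); the symmetry of phloroglucinol allows only one bis-ether, which should be the main component with two equivalents of reagent.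

Step 2
Reactants: 2 3,5-bis(methoxymethoxy)phenol
Product: 3 3,5-bis(methoxymethoxy)phenyl N-isopropylcarbamate
Conditions: i-PrNCO, Et3N (cat.), CH2Cl2, rt
Reagents that add atoms: isopropyl isocyanate CC(C)N=C=O
Why: base-catalysed addition of a phenol to an isocyanate gives the aryl carbamate that serves as director and as masked triflate.

Step 3
Reactants: 3 3,5-bis(methoxymethoxy)phenyl N-isopropylcarbamate
Product: 7 3,5-bis(methoxymethoxy)-2-(trimethylsilyl)phenyl N-isopropylcarbamate, via N-silyl carbamate 4 (not isolated), via ortho-lithio carbamate 5 (not isolated), via N-silyl arylsilane 6 (not isolated)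
Conditions: TBSOTf, TMEDA, Et2O, 0 °C to rt; n-BuLi (2.2 equiv), TMEDA, −78 °C; TMSCl, −78 °C to rt; cold aq NaHSO4 work-up
Reagents that add atoms: chlorotrimethylsilane C[Si](C)(C)Cl
Why: carbamate-directed ortho-metalation after in-situ N-silylation, then silyl quench; the carbamate is the strongest director, its two ortho sites are equivalent and each is also flanked by a MOM-oxy group, so lithiation should occur there and not between the two MOM ethers, and the N-silyl group is lost on aqueous work-up.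

Step 4
Reactants: 7 3,5-bis(methoxymethoxy)-2-(trimethylsilyl)phenyl N-isopropylcarbamate
Product: 9 3,5-bis(methoxymethoxy)-2-(trimethylsilyl)phenyl trifluoromethanesulfonate, via silyl phenol 8 (not isolated)
Conditions: Et2NH, DBU, MeCN, 40 °C; then PhNTf2, rt
Reagents that add atoms: N-phenylbis(trifluoromethanesulfonimide) O=S(=O)(N(c1ccccc1)S(=O)(=O)C(F)(F)F)C(F)(F)F
Why: one-pot aminolysis of the secondary carbamate and O-triflation of the released phenoxide, under conditions mild enough to keep the aryl–silicon bond and the MOM ethers.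

Step 5
Reactants: 10 3,4-dihydroxybenzaldehyde; 11 3-chloro-3-methylbut-1-yne
Product: 12 3-hydroxy-4-[(2-methylbut-3-yn-2-yl)oxy]benzaldehyde
Conditions: DBU (1.1 equiv), CuCl2·2H2O (cat.), MeCN, 0 °C, argon
Reagents that add atoms: none
Why: copper-catalysed propargylic etherification of a phenol with a tertiary propargyl chloride; the 4-OH para to the formyl group is the more acidic one and with one equivalent of base should be the one that is ionised and alkylated.

Step 6
Reactants: 12 3-hydroxy-4-[(2-methylbut-3-yn-2-yl)oxy]benzaldehyde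
Product: 13 3-(methoxymethoxy)-4-[(2-methylbut-3-yn-2-yl)oxy]benzaldehyde
Conditions: MOMCl, i-Pr2NEt, CH2Cl2, 0 °C to rt
Reagents that add atoms: chloromethyl methyl ether COCCl
Why: MOM protection of the remaining phenol (Williamson-type) before heating, so that no free catechol hydroxyl can add to the alkyne or allene in the next step.

Step 7
Reactants: 13 3-(methoxymethoxy)-4-[(2-methylbut-3-yn-2-yl)oxy]benzaldehyde
Product: 15 8-(methoxymethoxy)-2,2-dimethyl-2H-chromene-6-carbaldehyde, via allenyl phenol 14 (not isolated)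
Conditions: PhNEt2, 190 °C
Reagents that add atoms: none
Why: aromatic propargyl Claisen rearrangement to the ortho-allenyl phenol, then 1,5-hydrogen shift and 6π oxa-electrocyclisation; only one ortho carbon (C5) is free, so a single chromene should form.

Step 8
Reactants: 15 8-(methoxymethoxy)-2,2-dimethyl-2H-chromene-6-carbaldehyde
Product: 16 6-(2,2-dibromoethenyl)-8-(methoxymethoxy)-2,2-dimethyl-2H-chromene
Conditions: CBr4, PPh3, Et3N, CH2Cl2, 0 °C
Reagents that add atoms: carbon tetrabromide BrC(Br)(Br)Br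
Why: first stage of the Corey–Fuchs reaction, a Wittig-type dibromo-olefination of the aldehyde, buffered with amine to protect the MOM ether.

Step 9
Reactants: 16 6-(2,2-dibromoethenyl)-8-(methoxymethoxy)-2,2-dimethyl-2H-chromene
Product: 18 3-[8-(methoxymethoxy)-2,2-dimethyl-2H-chromen-6-yl]prop-2-ynoic acid, via lithium acetylide 17 (not isolated)
Conditions: n-BuLi (2.2 equiv), THF, −78 °C; CO2 (g), −78 to 0 °C; cold dilute HCl to pH 3
Reagents that add atoms: carbon dioxide O=C=O
Why: second stage of the Corey–Fuchs reaction (bromine–lithium exchange, Fritsch–Buttenberg–Wiechell rearrangement, deprotonation) gives the lithium acetylide, which is carboxylated by CO2.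

Step 10
Reactants: 9 3,5-bis(methoxymethoxy)-2-(trimethylsilyl)phenyl trifluoromethanesulfonate (1.5 equiv); 18 3-[8-(methoxymethoxy)-2,2-dimethyl-2H-chromen-6-yl]prop-2-ynoic acid
Product: 21 5,7-bis(methoxymethoxy)-2-[8-(methoxymethoxy)-2,2-dimethyl-2H-chromen-6-yl]-4H-chromen-4-one, via 3,5-bis(methoxymethoxy)benzyne 19 (not isolated), via ortho-hydroxyaryl ynone 20 (not isolated)
Conditions: CsF (4 equiv), THF, sealed tube, 100–125 °C
Reagents that add atoms: none
Why: Fluoride removes the trimethylsilyl group of 9 and triflate leaves to give aryne 19; the carboxylate of 18 adds through oxygen to the aryne carbon remote from the flanking MOM-oxy group, the aryl anion formed next to that group takes the acyl carbon in a 1,3 oxygen-to-carbon acyl shift to give the phenoxide of ynone 20, and the phenoxide adds to the ynone to close ring C. The closest known reaction type is the fluoride-induced insertion of arynes into the C–O bond of carboxylic acids, which with arylpropiolic acids is known to run on to flavones. The pyranone closes in the 6-endo-dig mode (O1–C2), because attack at the β-carbon is a conjugate addition whose charge is taken up by the carbonyl, whereas 5-exo attack at the α-carbon (aurone) would leave an unstabilised vinyl anion. No stereocentre is formed. The step needs regioselectivity at the aryne: the MOM-oxy group on one flank stabilises negative charge on its neighbour by induction while the other flank carries only hydrogen, so oxygen should end up on C8a and the acyl group on C4a, which places the two MOM-oxy groups at C5 and C7.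

Step 11
Reactants: 21 5,7-bis(methoxymethoxy)-2-[8-(methoxymethoxy)-2,2-dimethyl-2H-chromen-6-yl]-4H-chromen-4-one
Product: 24 3-hydroxy-5,7-bis(methoxymethoxy)-2-[8-(methoxymethoxy)-2,2-dimethyl-2H-chromen-6-yl]-4H-chromen-4-one, via 3-lithioflavone 22 (not isolated), via flavon-3-yl boronate 23 (not isolated)
Conditions: LiN(i-Pr)2, THF, −78 °C; B(OMe)3, −78 to 0 °C; AcOH then 30% aq H2O2, 0 °C to rt
Reagents that add atoms: hydrogen peroxide OO
Why: flavones are lithiated at C3 by lithium amide bases (the vinylic C–H α to the carbonyl, too weak a base for ortho-metalation of the MOM-oxy rings), and borylation followed by oxidative C–B to C–O conversion gives the flavonol without a peracid that would epoxidise the chromene double bond.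

Step 12
Reactants: 24 3-hydroxy-5,7-bis(methoxymethoxy)-2-[8-(methoxymethoxy)-2,2-dimethyl-2H-chromen-6-yl]-4H-chromen-4-one
Product: 25 3,5,7-trihydroxy-2-(8-hydroxy-2,2-dimethyl-2H-chromen-6-yl)-4H-chromen-4-one
Conditions: 3 M aq HCl, MeOH, 50 °C
Reagents that add atoms: none
Why: acid-catalysed acetal exchange removes the three MOM groups; it is placed here, before the acid-sensitive ortho-(1,1-dimethylallyl)phenol exists, and the 2,2-dimethylchromene should tolerate dilute methanolic HCl.

Step 13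
Reactants: 25 3,5,7-trihydroxy-2-(8-hydroxy-2,2-dimethyl-2H-chromen-6-yl)-4H-chromen-4-one; 26 1-bromo-3-methylbut-2-ene (1.05 equiv)
Product: 27 3,5-dihydroxy-2-(8-hydroxy-2,2-dimethyl-2H-chromen-6-yl)-7-[(3-methylbut-2-en-1-yl)oxy]-4H-chromen-4-one
Conditions: K2CO3 (1.1 equiv), acetone, rt, argon
Reagents that add atoms: none
Why: Williamson etherification under acidity control; the 7-OH, para to the C4 carbonyl, is the most acidic of the four hydroxyls (5-OH is chelated, 3-OH and the ring B hydroxyl are weaker acids), so one equivalent of base and bromide should alkylate O7.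

Step 14
Reactants: 27 3,5-dihydroxy-2-(8-hydroxy-2,2-dimethyl-2H-chromen-6-yl)-7-[(3-methylbut-2-en-1-yl)oxy]-4H-chromen-4-one
Product: 28 2-[8-(acetyloxy)-2,2-dimethyl-2H-chromen-6-yl]-7-[(3-methylbut-2-en-1-yl)oxy]-4-oxo-4H-chromene-3,5-diyl diacetate
Conditions: Ac2O, pyridine, DMAP (cat.), rt to 50 °C
Reagents that add atoms: acetic anhydride CC(=O)OC(C)=O
Why: nucleophile-catalysed O-acetylation of all three remaining hydroxyls, which in particular removes the hydrogen bond between the 5-OH and the C4 carbonyl before the rearrangement.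

Step 15
Reactants: 28 2-[8-(acetyloxy)-2,2-dimethyl-2H-chromen-6-yl]-7-[(3-methylbut-2-en-1-yl)oxy]-4-oxo-4H-chromene-3,5-diyl diacetate
Product: 30 2-[8-(acetyloxy)-2,2-dimethyl-2H-chromen-6-yl]-8-(2-methylbut-3-en-2-yl)-4-oxo-4H-chromene-3,5,7-triyl triacetate, via 7-hydroxy triacetate 29 (not isolated)
Conditions: PhNEt2, Ac2O, sealed tube, 190 °C
Reagents that add atoms: acetic anhydride CC(=O)OC(C)=O
Why: aromatic Claisen rearrangement, a [3,3] shift that inverts the prenyl unit into the 1,1-dimethylallyl group on an ortho carbon; with the 5-oxygen acetylated and no chelate, the bond fixation of the chromone (higher C7–C8 double-bond character) and the smaller steric demand beside ring oxygen O1 should send the group to C8 and not C6, and the anhydride traps the hindered phenol before it can rearrange further or add to the new alkene.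

Step 16
Reactants: 30 2-[8-(acetyloxy)-2,2-dimethyl-2H-chromen-6-yl]-8-(2-methylbut-3-en-2-yl)-4-oxo-4H-chromene-3,5,7-triyl triacetate
Product: 31 Broussonol A
Conditions: NH3 (7 M in MeOH), 0 °C to rt, argon
Reagents that add atoms: none
Why: ammonolysis of the four aryl and enol acetates under mild, non-acidic conditions releases the tetraphenol and leaves the terminal alkene and the chromene untouched.

**Compound list**

1 | phloroglucinol | Oc1cc(O)cc(O)c1 | starting material
2 | 3,5-bis(methoxymethoxy)phenol | COCOc1cc(O)cc(OCOC)c1 | intermediate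
3 | 3,5-bis(methoxymethoxy)phenyl N-isopropylcarbamate | CC(C)NC(=O)Oc1cc(OCOC)cc(OCOC)c1 | intermediate
4 | 3,5-bis(methoxymethoxy)phenyl N-(tert-butyldimethylsilyl)-N-isopropylcarbamate | CC(C)N(C(=O)Oc1cc(OCOC)cc(OCOC)c1)[Si](C)(C)C(C)(C)C | intermediate
5 | 2-lithio-3,5-bis(methoxymethoxy)phenyl N-(tert-butyldimethylsilyl)-N-isopropylcarbamate | CC(C)N(C(=O)Oc1cc(OCOC)cc(OCOC)c1[Li])[Si](C)(C)C(C)(C)C | intermediate
6 | 3,5-bis(methoxymethoxy)-2-(trimethylsilyl)phenyl N-(tert-butyldimethylsilyl)-N-isopropylcarbamate | CC(C)N(C(=O)Oc1cc(OCOC)cc(OCOC)c1[Si](C)(C)C)[Si](C)(C)C(C)(C)C | intermediate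
7 | 3,5-bis(methoxymethoxy)-2-(trimethylsilyl)phenyl N-isopropylcarbamate | CC(C)NC(=O)Oc1cc(OCOC)cc(OCOC)c1[Si](C)(C)C | intermediate
8 | 3,5-bis(methoxymethoxy)-2-(trimethylsilyl)phenol | COCOc1cc(O)c([Si](C)(C)C)c(OCOC)c1 | intermediate
9 | 3,5-bis(methoxymethoxy)-2-(trimethylsilyl)phenyl trifluoromethanesulfonate | COCOc1cc(OCOC)c([Si](C)(C)C)c(OS(=O)(=O)C(F)(F)F)c1 | intermediate
10 | 3,4-dihydroxybenzaldehyde | O=Cc1ccc(O)c(O)c1 | starting material
11 | 3-chloro-3-methylbut-1-yne | CC(C)(Cl)C#C | starting material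
12 | 3-hydroxy-4-[(2-methylbut-3-yn-2-yl)oxy]benzaldehyde | O=Cc1ccc(OC(C)(C)C#C)c(O)c1 | intermediate
13 | 3-(methoxymethoxy)-4-[(2-methylbut-3-yn-2-yl)oxy]benzaldehyde | O=Cc1ccc(OC(C)(C)C#C)c(OCOC)c1 | intermediate
14 | 4-hydroxy-3-(methoxymethoxy)-5-(3-methylbuta-1,2-dien-1-yl)benzaldehyde | O=Cc1cc(OCOC)c(O)c(C=C=C(C)C)c1 | intermediate
15 | 8-(methoxymethoxy)-2,2-dimethyl-2H-chromene-6-carbaldehyde | O=Cc1cc(OCOC)c2c(c1)C=CC(C)(C)O2 | intermediate
16 | 6-(2,2-dibromoethenyl)-8-(methoxymethoxy)-2,2-dimethyl-2H-chromene | BrC(Br)=Cc1cc(OCOC)c2c(c1)C=CC(C)(C)O2 | intermediate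
17 | lithium [8-(methoxymethoxy)-2,2-dimethyl-2H-chromen-6-yl]acetylide | [Li]C#Cc1cc(OCOC)c2c(c1)C=CC(C)(C)O2 | intermediate
18 | 3-[8-(methoxymethoxy)-2,2-dimethyl-2H-chromen-6-yl]prop-2-ynoic acid | OC(=O)C#Cc1cc(OCOC)c2c(c1)C=CC(C)(C)O2 | intermediate
19 | 3,5-bis(methoxymethoxy)benzyne | COCOC1=CC(OCOC)=CC#C1 | intermediate
20 | 1-[2-hydroxy-4,6-bis(methoxymethoxy)phenyl]-3-[8-(methoxymethoxy)-2,2-dimethyl-2H-chromen-6-yl]prop-2-yn-1-one | COCOc1cc(O)c(C(=O)C#Cc2cc(OCOC)c3c(c2)C=CC(C)(C)O3)c(OCOC)c1 | intermediate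
21 | 5,7-bis(methoxymethoxy)-2-[8-(methoxymethoxy)-2,2-dimethyl-2H-chromen-6-yl]-4H-chromen-4-one | COCOc1cc(OCOC)c2c(=O)cc(-c3cc(OCOC)c4c(c3)C=CC(C)(C)O4)oc2c1 | intermediate
22 | 3-lithio-5,7-bis(methoxymethoxy)-2-[8-(methoxymethoxy)-2,2-dimethyl-2H-chromen-6-yl]-4H-chromen-4-one | COCOc1cc(OCOC)c2c(=O)c([Li])c(-c3cc(OCOC)c4c(c3)C=CC(C)(C)O4)oc2c1 | intermediate
23 | dimethyl {5,7-bis(methoxymethoxy)-2-[8-(methoxymethoxy)-2,2-dimethyl-2H-chromen-6-yl]-4-oxo-4H-chromen-3-yl}boronate | COCOc1cc(OCOC)c2c(=O)c(B(OC)OC)c(-c3cc(OCOC)c4c(c3)C=CC(C)(C)O4)oc2c1 | intermediate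
24 | 3-hydroxy-5,7-bis(methoxymethoxy)-2-[8-(methoxymethoxy)-2,2-dimethyl-2H-chromen-6-yl]-4H-chromen-4-one | COCOc1cc(OCOC)c2c(=O)c(O)c(-c3cc(OCOC)c4c(c3)C=CC(C)(C)O4)oc2c1 | intermediate
25 | 3,5,7-trihydroxy-2-(8-hydroxy-2,2-dimethyl-2H-chromen-6-yl)-4H-chromen-4-one | Oc1cc(O)c2c(=O)c(O)c(-c3cc(O)c4c(c3)C=CC(C)(C)O4)oc2c1 | intermediate
26 | 1-bromo-3-methylbut-2-ene | CC(C)=CCBr | starting material
27 | 3,5-dihydroxy-2-(8-hydroxy-2,2-dimethyl-2H-chromen-6-yl)-7-[(3-methylbut-2-en-1-yl)oxy]-4H-chromen-4-one | CC(C)=CCOc1cc(O)c2c(=O)c(O)c(-c3cc(O)c4c(c3)C=CC(C)(C)O4)oc2c1 | intermediate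
28 | 2-[8-(acetyloxy)-2,2-dimethyl-2H-chromen-6-yl]-7-[(3-methylbut-2-en-1-yl)oxy]-4-oxo-4H-chromene-3,5-diyl diacetate | CC(C)=CCOc1cc(OC(C)=O)c2c(=O)c(OC(C)=O)c(-c3cc(OC(C)=O)c4c(c3)C=CC(C)(C)O4)oc2c1 | intermediate
29 | 2-[8-(acetyloxy)-2,2-dimethyl-2H-chromen-6-yl]-7-hydroxy-8-(2-methylbut-3-en-2-yl)-4-oxo-4H-chromene-3,5-diyl diacetate | C=CC(C)(C)c1c(O)cc(OC(C)=O)c2c(=O)c(OC(C)=O)c(-c3cc(OC(C)=O)c4c(c3)C=CC(C)(C)O4)oc12 | intermediate
30 | 2-[8-(acetyloxy)-2,2-dimethyl-2H-chromen-6-yl]-8-(2-methylbut-3-en-2-yl)-4-oxo-4H-chromene-3,5,7-triyl triacetate | C=CC(C)(C)c1c(OC(C)=O)cc(OC(C)=O)c2c(=O)c(OC(C)=O)c(-c3cc(OC(C)=O)c4c(c3)C=CC(C)(C)O4)oc12 | intermediate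
31 | Broussonol A, 3,5,7-trihydroxy-2-(8-hydroxy-2,2-dimethyl-2H-chromen-6-yl)-8-(2-methylbut-3-en-2-yl)-4H-chromen-4-one | C=CC(C)(C)c1c(O)cc(O)c2c(=O)c(O)c(-c3cc(O)c4c(c3)C=CC(C)(C)O4)oc12 | target

**Step count**

Total: 16 steps. Longest linear sequence: 12 steps (steps 5 to 16, from 3,4-dihydroxybenzaldehyde); the aryne precursor branch (steps 1 to 4) joins at step 10.

**Steps most likely to fail, with fallbacks**

Step 10. The aryl anion formed after carboxylate addition may be protonated before it takes the acyl group, so that the reaction stops at the aryl propiolate. The propiolate may also lose CO2 at the temperature needed, or the phenoxide may close in the 5-exo mode. The fallback assembles the same ynone by acetylide addition instead of aryne insertion. It sets out from dibromoalkene 16 and comes back to the route at ynone 20 and flavone 21. Commercial 2,4,6-trihydroxybenzaldehyde is protected at its two non-chelated hydroxyls (MOMCl, 2 equiv, i-Pr2NEt, CH2Cl2) to give 2-hydroxy-4,6-bis(methoxymethoxy)benzaldehyde F1. Its sodium phenoxide (NaH, THF) is treated at −78 °C with acetylide 17, generated from 16 with n-BuLi as in step 9, to give racemic 2-{1-hydroxy-3-[8-(methoxymethoxy)-2,2-dimethyl-2H-chromen-6-yl]prop-2-yn-1-yl}-3,5-bis(methoxymethoxy)phenol F2. MnO2 in CH2Cl2 should oxidise the benzylic propargylic alcohol to 20, and Et2NH in EtOH should close 20 to 21 by 6-endo oxa-Michael cyclisation.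

Step 15. The allyl unit may migrate to C6 instead of C8, or the ether may fragment with loss of the prenyl group or rearrange further at the temperature required. The fallback places the 1,1-dimethylallyl group on ring A before ring C exists, at a stage where the two ortho carbons are equivalent by symmetry, and then builds ring C by the acetylide route. It sets out from phenol 2 and comes back to the route only at target 31.
- Phenol 2 is O-alkylated with 26 (K2CO3, acetone) to 1,3-bis(methoxymethoxy)-5-[(3-methylbut-2-en-1-yl)oxy]benzene F3.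
- Thermal Claisen rearrangement (PhNEt2, 190 °C) has two equivalent ortho positions and should give a single ortho product, 3,5-bis(methoxymethoxy)-2-(2-methylbut-3-en-2-yl)phenol F4.
- Magnesium-mediated ortho-formylation (MgCl2, Et3N, paraformaldehyde, MeCN, reflux) at the only free ortho position gives 2-hydroxy-4,6-bis(methoxymethoxy)-3-(2-methylbut-3-en-2-yl)benzaldehyde F5.
- Addition of acetylide 17 to its sodium phenoxide gives racemic 2-{1-hydroxy-3-[8-(methoxymethoxy)-2,2-dimethyl-2H-chromen-6-yl]prop-2-yn-1-yl}-3,5-bis(methoxymethoxy)-6-(2-methylbut-3-en-2-yl)phenol F6.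
- MnO2 gives 1-[2-hydroxy-4,6-bis(methoxymethoxy)-3-(2-methylbut-3-en-2-yl)phenyl]-3-[8-(methoxymethoxy)-2,2-dimethyl-2H-chromen-6-yl]prop-2-yn-1-one F7.
- Et2NH in EtOH closes it to 5,7-bis(methoxymethoxy)-2-[8-(methoxymethoxy)-2,2-dimethyl-2H-chromen-6-yl]-8-(2-methylbut-3-en-2-yl)-4H-chromen-4-one F8.
- C3 hydroxylation as in step 11 gives 3-hydroxy-5,7-bis(methoxymethoxy)-2-[8-(methoxymethoxy)-2,2-dimethyl-2H-chromen-6-yl]-8-(2-methylbut-3-en-2-yl)-4H-chromen-4-one F9.
- The three MOM groups are removed with dilute HCl in MeOH at rt, kept mild because the 1,1-dimethylallyl group is already present, to give 31.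

Step 13. Alkylation at O3, or at two oxygens, may compete with alkylation at O7. The fallback singles out the 7-oxygen by selective deacylation instead of selective alkylation. It sets out from tetraol 25 and comes back at triacetate 28, replacing steps 13 and 14. Tetraol 25 is peracetylated (Ac2O, pyridine, DMAP) to 2-[8-(acetyloxy)-2,2-dimethyl-2H-chromen-6-yl]-4-oxo-4H-chromene-3,5,7-triyl triacetate F10. PhSH and imidazole in N-methylpyrrolidone at 0 °C should remove only the 7-O-acetyl group, the most electrophilic aryl ester (para to the C4 carbonyl), to give 2-[8-(acetyloxy)-2,2-dimethyl-2H-chromen-6-yl]-7-hydroxy-4-oxo-4H-chromene-3,5-diyl diacetate F11. Mitsunobu etherification with 3-methylbut-2-en-1-ol (PPh3, diisopropyl azodicarboxylate, THF, 0 °C) then gives 28.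

**Further compounds**

F1 | step 10 | 2-hydroxy-4,6-bis(methoxymethoxy)benzaldehyde | O=Cc1c(O)cc(OCOC)cc1OCOC
F2 | step 10 | 2-{1-hydroxy-3-[8-(methoxymethoxy)-2,2-dimethyl-2H-chromen-6-yl]prop-2-yn-1-yl}-3,5-bis(methoxymethoxy)phenol (racemic) | OC(C#Cc1cc(OCOC)c2c(c1)C=CC(C)(C)O2)c1c(O)cc(OCOC)cc1OCOC
F3 | step 15 | 1,3-bis(methoxymethoxy)-5-[(3-methylbut-2-en-1-yl)oxy]benzene | CC(C)=CCOc1cc(OCOC)cc(OCOC)c1
F4 | step 15 | 3,5-bis(methoxymethoxy)-2-(2-methylbut-3-en-2-yl)phenol | C=CC(C)(C)c1c(O)cc(OCOC)cc1OCOC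
F5 | step 15 | 2-hydroxy-4,6-bis(methoxymethoxy)-3-(2-methylbut-3-en-2-yl)benzaldehyde | C=CC(C)(C)c1c(O)c(C=O)c(OCOC)cc1OCOC
F6 | step 15 | 2-{1-hydroxy-3-[8-(methoxymethoxy)-2,2-dimethyl-2H-chromen-6-yl]prop-2-yn-1-yl}-3,5-bis(methoxymethoxy)-6-(2-methylbut-3-en-2-yl)phenol (racemic) | C=CC(C)(C)c1c(O)c(C(O)C#Cc2cc(OCOC)c3c(c2)C=CC(C)(C)O3)c(OCOC)cc1OCOC
F7 | step 15 | 1-[2-hydroxy-4,6-bis(methoxymethoxy)-3-(2-methylbut-3-en-2-yl)phenyl]-3-[8-(methoxymethoxy)-2,2-dimethyl-2H-chromen-6-yl]prop-2-yn-1-one | C=CC(C)(C)c1c(O)c(C(=O)C#Cc2cc(OCOC)c3c(c2)C=CC(C)(C)O3)c(OCOC)cc1OCOC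
F8 | step 15 | 5,7-bis(methoxymethoxy)-2-[8-(methoxymethoxy)-2,2-dimethyl-2H-chromen-6-yl]-8-(2-methylbut-3-en-2-yl)-4H-chromen-4-one | C=CC(C)(C)c1c(OCOC)cc(OCOC)c2c(=O)cc(-c3cc(OCOC)c4c(c3)C=CC(C)(C)O4)oc12
F9 | step 15 | 3-hydroxy-5,7-bis(methoxymethoxy)-2-[8-(methoxymethoxy)-2,2-dimethyl-2H-chromen-6-yl]-8-(2-methylbut-3-en-2-yl)-4H-chromen-4-one | C=CC(C)(C)c1c(OCOC)cc(OCOC)c2c(=O)c(O)c(-c3cc(OCOC)c4c(c3)C=CC(C)(C)O4)oc12
F10 | step 13 | 2-[8-(acetyloxy)-2,2-dimethyl-2H-chromen-6-yl]-4-oxo-4H-chromene-3,5,7-triyl triacetate | CC(=O)Oc1cc(OC(C)=O)c2c(=O)c(OC(C)=O)c(-c3cc(OC(C)=O)c4c(c3)C=CC(C)(C)O4)oc2c1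
F11 | step 13 | 2-[8-(acetyloxy)-2,2-dimethyl-2H-chromen-6-yl]-7-hydroxy-4-oxo-4H-chromene-3,5-diyl diacetate | Oc1cc(OC(C)=O)c2c(=O)c(OC(C)=O)c(-c3cc(OC(C)=O)c4c(c3)C=CC(C)(C)O4)oc2c1
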